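**Plan**
- Retrosynthesis, in imidazo[1,2-a]pyrazin-3(7H)-one numbering: the pyrazine ring is opened at N7–C6 and N4–C5 in one cut, giving an amino-imidazolone and an arylglyoxal; the imidazolone is then opened at N4–C8a and the amide at N1–C8a.
- Enabling feature: N4–C8a–C8–N7 is a 1,4-N,N-dinucleophile that already exists in the imidazolone obtained by cyclodehydrating Phe-Tyr-NH2, and C5–C6(aryl) sits at the oxidation level of an arylglyoxal, so the six-membered ring can close by loss of two waters without any redox reagent.
- Forward: peptide coupling joins the chain, silylative cyclodehydration closes the five-membered ring, Boc removal frees N7, and the pyrazine ring is closed last. The glyoxal carries its phenol as a MOM ether (two steps from 4'-hydroxyacetophenone), which the acid finish of the last step removes.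
- Stereochemistry: the target has no stereocentre. C8 and C2 come from L-Phe and L-Tyr and both become sp2 in the last step, so no stereocontrol is needed.

Key step: step 6

Assumption: since the given SMILES contains no stereocentre, the "single enantiomer" is the achiral compound itself. Intermediates are drawn with the configurations inherited from the L-amino acids, although ring C5 of the imidazolones is expected to epimerise, which is without consequence.

**Step 1**
Reactants: 1 Boc-L-phenylalanine; 2 L-tyrosinamide
Product: 3 Boc-L-Phe-L-Tyr-NH2, tert-butyl N-[(2S)-1-{[(2S)-1-amino-3-(4-hydroxyphenyl)-1-oxopropan-2-yl]amino}-1-oxo-3-phenylpropan-2-yl]carbamate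
Conditions: EDC·HCl, HOBt, DMF, 0 °C → rt
Reagents that add atoms: none
Why: Carbodiimide/HOBt amide coupling, in which the α-amine of 2 is far more nucleophilic than its phenol or primary amide, the urethane on 1 suppresses azlactone-type racemisation, and no new stereocentre is formed.

**Step 2**
Reactants: 3 Boc-L-Phe-L-Tyr-NH2
Product: 5 Boc-protected imidazolone (5S)-2-[(1S)-1-[(tert-butoxycarbonyl)amino]-2-phenylethyl]-5-(4-hydroxybenzyl)-3,5-dihydro-4H-imidazol-4-one, via silyl ether 4 (not isolated)
Conditions: HMDS, (NH4)2SO4 (cat.), pyridine, 100 °C, Ar; then MeOH, rt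
Reagents that add atoms: none
Why: Silylative cyclodehydration of an α-acylamino carboxamide to an imidazol-4-one (the HMDS ring closure used for imidazolinone chromophores), in which the silylated primary amide nitrogen adds to the O-silyl imidate of the Phe carbonyl (5-exo-trig) and hexamethyldisiloxane leaves, so no water or hydroxide is present to reopen the ring or attack the carbamate; the phenol is silylated in passing and freed by methanol, no stereocentre is formed, and 5 is kept under argon because C5–H imidazolones autoxidise.

**Step 3**
Reactants: 5 Boc-protected imidazolone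
Product: 6 (5S)-2-[(1S)-1-amino-2-phenylethyl]-5-(4-hydroxybenzyl)-3,5-dihydro-4H-imidazol-4-one hydrochloride
Conditions: HCl (4 M in 1,4-dioxane), 0 °C → rt; Et2O trituration
Reagents that add atoms: hydrogen chloride, Cl
Why: Acidolysis of the tert-butyl carbamate (Boc removal) under anhydrous conditions, which should spare the hydrolytically labile imidazolone, and isolation as the hydrochloride keeps the primary amine from aminolysing the ring of a second molecule.

**Step 4**
Reactants: 7 4'-hydroxyacetophenone
Product: 8 1-[4-(methoxymethoxy)phenyl]ethan-1-one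
Conditions: MOMCl, K2CO3, acetone, 0 °C → rt
Reagents that add atoms: chloromethyl methyl ether, COCCl
Why: Williamson-type O-alkylation of the phenoxide (MOM protection), giving an acetal that is stable to the basic stage of step 6 and prevents the phenoxide donation that would deactivate the aryl ketone there.

**Step 5**
Reactants: 8 1-[4-(methoxymethoxy)phenyl]ethan-1-one
Product: 9 4-(methoxymethoxy)phenylglyoxal hydrate, 2,2-dihydroxy-1-[4-(methoxymethoxy)phenyl]ethan-1-one
Conditions: SeO2, 1,4-dioxane/H2O, 90 °C; crystallisation from water
Reagents that add atoms: selenium dioxide, O=[Se]=O; water, O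
Why: Riley oxidation of an aryl methyl ketone to the arylglyoxal, isolated as its crystalline hydrate, in a medium that is only weakly acidic and should leave the aryl MOM ether intact.

**Step 6**
Reactants: 6 amino-imidazolone hydrochloride; 9 4-(methoxymethoxy)phenylglyoxal hydrate
Product: 12 coelenterazine, via free amine 10 (not isolated), via MOM ether 11 (not isolated)
Conditions: NaOH (3.3 equiv), degassed MeOH/H2O, −40 → −10 °C, Ar; then HCl/MeOH, 50 °C, Ar; precipitation at pH ≈ 6 under Ar
Reagents that add atoms: none
Why: Proposed new method: hydroxide frees amine 10 and deprotonates its ring N–H; the primary amine (N7) should then condense with the aryl ketone of 9 to the C6 ketimine while the amidate-type ring nitrogen (N4) adds to the aldehyde carbon (C5), and whichever event comes second is a 6-exo-trig closure of the pyrazine ring. Removal of the doubly activated C8 proton expels the C5 hydroxyl (E1cB through the azaallyl system) and a proton shift from C2 to N7 gives the C2=N1/C8a=C8/C5=C6 array of 11 with no redox step; methanolic HCl then completes dehydration, cleaves the MOM acetal and leaves the product in its oxygen-tolerant protonated form. The closest known reaction types are the Jones 2(1H)-pyrazinone synthesis (α-amino amide plus arylglyoxal, NaOH, low temperature) and its α-amino amidine counterpart leading to 3-alkyl-5-aryl-2-aminopyrazines; a cyclic N-acylamidine has not served as the N–C–C–N partner. No stereocentre is created, and the two inherited ones (C8, C2) are destroyed. The step needs amine-to-ketone and ring-N-to-aldehyde regiochemistry, which is the sense both precedents show at low temperature, where the aldehyde rests as hydrate or hemiacetal and the ketone, kept electrophilic because its para oxygen is a MOM ether and not a phenoxide, is the free carbonyl; it also needs closure through N4 and not N1, which rests on the imidazolone anion reacting at the nitrogen next to its carbonyl, as in the base-mediated N-alkylation of 2-alkylimidazolin-4-ones, N1 being flanked by the substituted C2.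

**Compound list**
1 | Boc-L-phenylalanine | CC(C)(C)OC(=O)N[C@@H](Cc1ccccc1)C(=O)O | starting material
2 | L-tyrosinamide | N[C@@H](Cc1ccc(O)cc1)C(N)=O | starting material
3 | Boc-L-Phe-L-Tyr-NH2 | CC(C)(C)OC(=O)N[C@@H](Cc1ccccc1)C(=O)N[C@@H](Cc1ccc(O)cc1)C(N)=O | intermediate
4 | aryl trimethylsilyl ether of 5 (further reversible silylation of the ring not drawn; not isolated) | CC(C)(C)OC(=O)N[C@@H](Cc1ccccc1)C1=N[C@@H](Cc2ccc(O[Si](C)(C)C)cc2)C(=O)N1 | intermediate
5 | (5S)-2-[(1S)-1-[(tert-butoxycarbonyl)amino]-2-phenylethyl]-5-(4-hydroxybenzyl)-3,5-dihydro-4H-imidazol-4-one | CC(C)(C)OC(=O)N[C@@H](Cc1ccccc1)C1=N[C@@H](Cc2ccc(O)cc2)C(=O)N1 | intermediate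
6 | (5S)-2-[(1S)-1-amino-2-phenylethyl]-5-(4-hydroxybenzyl)-3,5-dihydro-4H-imidazol-4-one hydrochloride | Cl.N[C@@H](Cc1ccccc1)C1=N[C@@H](Cc2ccc(O)cc2)C(=O)N1 | intermediate
7 | 4'-hydroxyacetophenone | CC(=O)c1ccc(O)cc1 | starting material
8 | 1-[4-(methoxymethoxy)phenyl]ethan-1-one | COCOc1ccc(cc1)C(C)=O | intermediate
9 | 4-(methoxymethoxy)phenylglyoxal hydrate | COCOc1ccc(cc1)C(=O)C(O)O | intermediate
10 | (5S)-2-[(1S)-1-amino-2-phenylethyl]-5-(4-hydroxybenzyl)-3,5-dihydro-4H-imidazol-4-one (free base of 6; not isolated) | N[C@@H](Cc1ccccc1)C1=N[C@@H](Cc2ccc(O)cc2)C(=O)N1 | intermediate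
11 | 8-benzyl-2-(4-hydroxybenzyl)-6-[4-(methoxymethoxy)phenyl]imidazo[1,2-a]pyrazin-3(7H)-one (not isolated) | O=c1c(Cc2ccc(O)cc2)nc2c(Cc3ccccc3)[nH]c(-c3ccc(OCOC)cc3)cn1-2 | intermediate
12 | coelenterazine, 8-benzyl-2-(4-hydroxybenzyl)-6-(4-hydroxyphenyl)imidazo[1,2-a]pyrazin-3(7H)-one | O=c1c(Cc2ccc(O)cc2)nc2c(Cc3ccccc3)[nH]c(-c3ccc(O)cc3)cn1-2 | target

**Step count**
Total: 6 steps. Longest linear sequence: 4 steps (1 → 3 → 5 → 6 → 12, steps 1, 2, 3 and 6); the glyoxal branch (7 → 8 → 9) is 2 steps and joins in step 6.

**Steps most likely to fail**

1. Step 6 (the proposed new method).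
 - Risks:
 - the amine may capture the aldehyde carbon, which leads to the 5-aryl isomer;
 - the ring may close through N1;
 - the imidazolone enolate may add reversibly through C2 to the aldehyde;
 - base may induce a hydride shift in the glyoxal or in the C5 carbinolamine;
 - the product anion may autoxidise before acidification.
 - Fallback (known chemistry, pyrazine ring first and imidazolone ring last), setting out from 9 and returning at 12: commercial racemic 2-amino-3-phenylpropanenitrile hydrochloride is taken through a Pinner reaction (HCl, EtOH, 0 °C) to ethyl 2-amino-3-phenylpropanimidate dihydrochloride F1 and ammonolysed (NH3, EtOH) to 2-amino-3-phenylpropanimidamide dihydrochloride F2. F2 and 9 are condensed with KOH in aqueous methanol at −30 °C to rt, the established amidine–glyoxal pyrazine synthesis, which should give 3-benzyl-5-[4-(methoxymethoxy)phenyl]pyrazin-2-amine F3. Separately, {4-[(tert-butyldimethylsilyl)oxy]benzyl}magnesium chloride F4, made from the commercial benzyl chloride and magnesium in THF, is added to ethyl diethoxyacetate at −78 °C to give 3-{4-[(tert-butyldimethylsilyl)oxy]phenyl}-1,1-diethoxypropan-2-one F5. Heating F3 with F5 in degassed aqueous HCl/ethanol at 80 °C under argon, the classical aminopyrazine–ketoacetal condensation, should close the imidazolone ring and remove the MOM and silyl groups in the same flask, giving 12.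

2. Step 2.
 - Risks: the ring closure may stall at the silylated open-chain stage, the Boc group may be lost thermally, and the ring may reopen hydrolytically or autoxidise at C5 during work-up.
 - Fallback, setting out from 1 and returning at 5: 1 is converted through its isobutyl mixed anhydride and aqueous ammonia into Boc-L-phenylalaninamide F6, thionated with Lawesson's reagent (THF, rt) to Boc-L-phenylalanine thioamide F7, and S-methylated (MeI, acetone) to the S-methyl thioimidate hydroiodide F8. F8 reacts with commercial L-tyrosine methyl ester (NaHCO3, MeOH, rt) to give the N-substituted amidine F9, whose amidine N–H closes onto the methyl ester on warming (the imidate/amino-ester imidazolone synthesis) to give 5.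

3. Step 5.
 - Risks: selenous acid may strip the MOM group at 90 °C, and the aldehyde may be over-oxidised to the arylglyoxylic acid.
 - Fallback, setting out from 8 and returning at 9: kinetic enolisation and silylation (LiHMDS, TMSCl, THF, −78 °C) gives trimethyl({1-[4-(methoxymethoxy)phenyl]ethenyl}oxy)silane F10. NBS in THF at 0 °C gives 2-bromo-1-[4-(methoxymethoxy)phenyl]ethan-1-one F11 without free acid, and Kornblum oxidation (DMSO, NaHCO3, rt to 50 °C) followed by aqueous work-up gives hydrate 9.

**Further compounds**
F1 | step 6 | ethyl 2-amino-3-phenylpropanimidate dihydrochloride (racemic) | Cl.Cl.CCOC(=N)C(N)Cc1ccccc1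
F2 | step 6 | 2-amino-3-phenylpropanimidamide dihydrochloride (racemic) | Cl.Cl.NC(=N)C(N)Cc1ccccc1
F3 | step 6 | 3-benzyl-5-[4-(methoxymethoxy)phenyl]pyrazin-2-amine | COCOc1ccc(cc1)-c1cnc(N)c(Cc2ccccc2)n1
F4 | step 6 | {4-[(tert-butyldimethylsilyl)oxy]benzyl}magnesium chloride | CC(C)(C)[Si](C)(C)Oc1ccc(C[Mg]Cl)cc1
F5 | step 6 | 3-{4-[(tert-butyldimethylsilyl)oxy]phenyl}-1,1-diethoxypropan-2-one | CCOC(OCC)C(=O)Cc1ccc(O[Si](C)(C)C(C)(C)C)cc1
F6 | step 2 | Boc-L-phenylalaninamide | CC(C)(C)OC(=O)N[C@@H](Cc1ccccc1)C(N)=O
F7 | step 2 | Boc-L-phenylalanine thioamide | CC(C)(C)OC(=O)N[C@@H](Cc1ccccc1)C(N)=S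
F8 | step 2 | methyl (2S)-2-[(tert-butoxycarbonyl)amino]-3-phenylpropanimidothioate hydroiodide | I.CC(C)(C)OC(=O)N[C@@H](Cc1ccccc1)C(=N)SC
F9 | step 2 | methyl N-{(2S)-2-[(tert-butoxycarbonyl)amino]-3-phenylpropanimidoyl}-L-tyrosinate | CC(C)(C)OC(=O)N[C@@H](Cc1ccccc1)C(=N)N[C@@H](Cc1ccc(O)cc1)C(=O)OC
F10 | step 5 | trimethyl({1-[4-(methoxymethoxy)phenyl]ethenyl}oxy)silane | COCOc1ccc(cc1)C(=C)O[Si](C)(C)C
F11 | step 5 | 2-bromo-1-[4-(methoxymethoxy)phenyl]ethan-1-one | COCOc1ccc(cc1)C(=O)CBr
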